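The route rests on taking the pentasubstituted benzene ring (C3a, C4, C5, C6, C7, C7a of the indenone) apart into three alkynes. The key step exploits two features. The lone ring hydrogen at C5, beside the azulenyl-bearing C6, betrays a terminal azulenyl alkyne. The three-atom bridge C1–C2–C3 between C7a and C3a betrays a ketone-tethered 1,6-diyne. One rhodium-catalysed [2+2+2] cycloaddition forms C3a–C7a, C4–C5 and C6–C7, closing the arene and the five-membered ring together. Its precursor is an open-chain nona-2,7-diyn-4-one with guaiazulen-3-yl at C5, methyl at C6 and a silyloxymethyl group on the distal alkyne. Dehydrogenation, desilylation and oxidation then finish.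

Key step: step 10

Assumption: the target has no stereocentre and hindered aryl–azulenyl rotation is not treated as a stereoelement. All sp3 centres of intermediates are racemic and are erased in step 11, so each SMILES shows one enantiomer of one relative configuration. Guaiazulen-3-yl means 5-isopropyl-3,8-dimethylazulen-1-yl.

Step 1
Reactants: 1 guaiazulene (7-isopropyl-1,4-dimethylazulene); 2 ethyl diazoacetate
Product: 3 ethyl 2-(guaiazulen-3-yl)acetate
Conditions: Rh2(OAc)4 (1 mol %), CH2Cl2, rt, 2 added slowly to excess 1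
Reagents that add atoms: none
Why: Carbenoid C–H functionalisation: the electrophilic rhodium carbene is attacked by C3, the only unsubstituted and most nucleophilic carbon of the five-membered ring, and a proton shift in the tropylium-type zwitterion restores the azulene, as known for metal-catalysed diazoacetate alkylation of azulenes.

Step 2
Reactants: 3 ethyl 2-(guaiazulen-3-yl)acetate
Product: 4 2-(guaiazulen-3-yl)-N-methoxy-N-methylacetamide
Conditions: MeNHOMe·HCl, i-PrMgCl, THF, −20 to 0 °C
Reagents that add atoms: N,O-dimethylhydroxylamine hydrochloride, CNOC.Cl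
Why: Weinreb amide formation by magnesium-amide aminolysis works best on this still unbranched ester, which is why it precedes the alkylation.

Step 3
Reactants: 5 propargyl alcohol
Product: 6 triisopropyl(prop-2-yn-1-yloxy)silane
Conditions: TIPSCl, imidazole, CH2Cl2, 0 °C to rt
Reagents that add atoms: chlorotriisopropylsilane, CC(C)[Si](Cl)(C(C)C)C(C)C
Why: Standard silyl ether protection of a primary alcohol, the bulky triisopropylsilyl group being chosen for base stability and as the steric marker of this alkyne terminus in step 10.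

Step 4
Reactants: 6 triisopropyl(prop-2-yn-1-yloxy)silane; 7 acetaldehyde
Product: 9 (±)-5-(triisopropylsilyloxy)pent-3-yn-2-ol, via lithium acetylide 8 (not isolated)
Conditions: n-BuLi, THF, −78 °C; then 7, −78 to 0 °C; H2O
Reagents that add atoms: n-butyllithium, [Li]CCCC (lithium in 8 only)
Why: Acetylide addition to an aldehyde; the new carbinol centre forms as a racemate and needs no control.

Step 5
Reactants: 9 (±)-5-(triisopropylsilyloxy)pent-3-yn-2-ol
Product: 10 (±)-5-(triisopropylsilyloxy)pent-3-yn-2-yl methanesulfonate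
Conditions: MsCl, Et3N, CH2Cl2, −20 to 0 °C, used without chromatography
Reagents that add atoms: methanesulfonyl chloride, CS(=O)(=O)Cl
Why: Mesylation of a secondary propargylic alcohol leaves the C–O stereocentre untouched and gives an activated SN2 electrophile.

Step 6
Reactants: 4 2-(guaiazulen-3-yl)-N-methoxy-N-methylacetamide; 10 (±)-5-(triisopropylsilyloxy)pent-3-yn-2-yl methanesulfonate
Product: 12 (±)-(2R*,3S*)-2-(guaiazulen-3-yl)-N-methoxy-N,3-dimethyl-6-(triisopropylsilyloxy)hex-4-ynamide, via sodium enolate 11 (not isolated)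
Conditions: NaN(SiMe3)2, THF, −78 °C; then 10, DMPU, −78 °C to rt
Reagents that add atoms: sodium bis(trimethylsilyl)amide, C[Si](C)(C)[N-][Si](C)(C)C.[Na+] (sodium in 11 only)
Why: SN2 enolate alkylation: NaN(SiMe3)2 deprotonates the amide α-CH2 without holding the weakly acidic C4-methyl anion of the azulene, the soft enolate displaces the activated propargylic mesylate with inversion, crowding stops a second alkylation, and the two new adjacent stereocentres need no control because both become sp2 in step 11.

Step 7
Reactants: 12 (±)-(2R*,3S*)-2-(guaiazulen-3-yl)-N-methoxy-N,3-dimethyl-6-(triisopropylsilyloxy)hex-4-ynamide; 13 1-propynylmagnesium bromide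
Product: 15 (±)-(5R*,6S*)-5-(guaiazulen-3-yl)-6-methyl-9-(triisopropylsilyloxy)nona-2,7-diyn-4-one, via magnesium chelate 14 (not isolated)
Conditions: 13 (0.5 M in THF, 2 equiv), THF, 0 °C to rt; cold pH 7 buffer
Reagents that add atoms: none
Why: Weinreb ketone synthesis: the slim, weakly basic alkynyl Grignard reagent adds once, chelate 14 holds until the neutral quench, and the acidic C5–H of the ynone is therefore never exposed to base.

Step 8
Reactants: 1 guaiazulene
Product: 17 guaiazulene-3-carbaldehyde, via iminium salt 16 (not isolated)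
Conditions: POCl3, DMF, 0 °C to rt; then aq NaOH
Reagents that add atoms: N,N-dimethylformamide, CN(C)C=O; water, O; phosphoryl chloride, O=P(Cl)(Cl)Cl (counter-ion of 16 only)
Why: Vilsmeier–Haack formylation occurs at C3, the only free position of the electron-rich five-membered ring, and hydrolysis of the stabilised iminium salt gives the aldehyde.

Step 9
Reactants: 17 guaiazulene-3-carbaldehyde
Product: 18 3-ethynylguaiazulene
Conditions: dimethyl (1-diazo-2-oxopropyl)phosphonate, K2CO3, MeOH, rt to 40 °C; kept cold under argon and used promptly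
Reagents that add atoms: dimethyl (1-diazo-2-oxopropyl)phosphonate, COP(=O)(OC)C(=[N+]=[N-])C(C)=O
Why: The Ohira–Bestmann variant of the Seyferth–Gilbert homologation converts the aldehyde into the terminal alkyne under mild carbonate conditions through a diazoalkene and a 1,2-hydrogen shift of the alkylidene carbene, a sequence that electron-rich aryl aldehydes undergo.

Step 10
Reactants: 15 (±)-(5R*,6S*)-5-(guaiazulen-3-yl)-6-methyl-9-(triisopropylsilyloxy)nona-2,7-diyn-4-one; 18 3-ethynylguaiazulene
Product: 19 (±)-trans-(2R*,3S*)-2,6-bis(guaiazulen-3-yl)-3,7-dimethyl-4-(triisopropylsilyloxymethyl)indan-1-one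
Conditions: [Rh(cod)2]BF4 (10 mol %), rac-BINAP (10 mol %), H2 pre-activation then argon, (CH2Cl)2, 15, then 18 (1.5 equiv) by syringe pump, rt to 60 °C
Reagents that add atoms: none
Why: After hydrogenative removal of cod, monovalent rhodium binds both alkynes of 15 and couples them oxidatively, which forms C3a–C7a and closes the five-membered carbocycle (C1, C2, C3, C3a, C7a) by intramolecular cyclometallation within a bicyclic rhodacyclopentadiene. Alkyne 18 then inserts into a Rh–C bond and reductive elimination follows, so that C4–C5 and C6–C7 are made and the six-membered ring closes directly as the arene in an intermolecular two-bond annulation. The closest known reaction type is the cationic rhodium/bisphosphine [2+2+2] cross-cyclotrimerisation of carbonyl-tethered unsymmetrical 1,6-diynes with terminal alkynes, which gives indanones, phthalides and fluorenones, and ethynylazulenes are known partners in metal-catalysed cyclotrimerisation. No stereocentre is created: C2 and C3 are carried over from 15, any cis isomer can relax to trans through the enol, and both centres vanish in step 11. The regioselectivity needed (azulenyl carbon to C7, CH carbon to C4) is secured by two substrate effects that point the same way: the triisopropylsilyloxymethyl arm makes C4 the crowded terminus that accepts only the unsubstituted alkyne carbon, and the ketone makes Rh–C7 the electron-poor, slower-migrating bond, so insertion starts at the electron-richer Rh–C4 bond and leaves the azulenyl carbon to pair with the methyl-bearing C7. The chemoselectivity needed (cross reaction over self reaction) rests on the two internal termini of 15, which slow its dimerisation, and on slow addition of 18, which keeps its homotrimerisation down.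

Step 11
Reactants: 19 (±)-trans-2,6-bis(guaiazulen-3-yl)-3,7-dimethyl-4-(triisopropylsilyloxymethyl)indan-1-one
Product: 21 2,6-bis(guaiazulen-3-yl)-3,7-dimethyl-4-(triisopropylsilyloxymethyl)inden-1-one, via trimethylsilyl enol ether 20 (not isolated)
Conditions: TMSOTf, Et3N, CH2Cl2, 0 °C; crude 20, Pd(OAc)2 (1.2 equiv), MeCN, rt to 40 °C
Reagents that add atoms: trimethylsilyl triflate, C[Si](C)(C)OS(=O)(=O)C(F)(F)F (silyl group in 20 only)
Why: Saegusa–Ito oxidation: soft enolisation gives 20 (only C2 carries an α-hydrogen, and no strong base touches the acidic C4 methyl groups of the azulenes), divalent palladium binds C2 from the face opposite the C3 methyl group and hence syn to C3–H, and β-hydride elimination gives the conjugated indenone and erases both stereocentres.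

Step 12
Reactants: 21 2,6-bis(guaiazulen-3-yl)-3,7-dimethyl-4-(triisopropylsilyloxymethyl)inden-1-one
Product: 22 2,6-bis(guaiazulen-3-yl)-4-(hydroxymethyl)-3,7-dimethylinden-1-one
Conditions: Bu4NF, AcOH (1:1), THF, 0 °C to rt
Reagents that add atoms: none
Why: Fluoride cleavage of the primary silyl ether, buffered with acetic acid so that the vinylogously acidic C3 methyl group and the indenone acceptor meet no basic fluoride or alkoxide.

Step 13
Reactants: 22 2,6-bis(guaiazulen-3-yl)-4-(hydroxymethyl)-3,7-dimethylinden-1-one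
Product: 23 2,6-bis(guaiazulen-3-yl)-3,7-dimethyl-1-oxoindene-4-carbaldehyde (CNP0222726.0)
Conditions: activated MnO2 (excess), CH2Cl2, rt
Reagents that add atoms: none
Why: Activated MnO2 oxidises benzylic alcohols selectively to aldehydes without over-oxidation and is mild enough for the alkylazulene units.

Compound list
1 | guaiazulene (7-isopropyl-1,4-dimethylazulene) | Cc1ccc2c(C)ccc(C(C)C)cc1-2 | starting material
2 | ethyl diazoacetate | CCOC(=O)C=[N+]=[N-] | starting material
3 | ethyl 2-(guaiazulen-3-yl)acetate | CCOC(=O)Cc1cc(C)c2cc(C(C)C)ccc(C)c1-2 | intermediate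
4 | 2-(guaiazulen-3-yl)-N-methoxy-N-methylacetamide | CON(C)C(=O)Cc1cc(C)c2cc(C(C)C)ccc(C)c1-2 | intermediate
5 | propargyl alcohol | C#CCO | starting material
6 | triisopropyl(prop-2-yn-1-yloxy)silane | C#CCO[Si](C(C)C)(C(C)C)C(C)C | intermediate
7 | acetaldehyde | CC=O | starting material
8 | lithium acetylide of 6 (formed in the flask) | [Li]C#CCO[Si](C(C)C)(C(C)C)C(C)C | intermediate
9 | (±)-5-(triisopropylsilyloxy)pent-3-yn-2-ol (one enantiomer drawn) | C[C@H](O)C#CCO[Si](C(C)C)(C(C)C)C(C)C | intermediate
10 | (±)-5-(triisopropylsilyloxy)pent-3-yn-2-yl methanesulfonate (one enantiomer drawn) | C[C@H](OS(C)(=O)=O)C#CCO[Si](C(C)C)(C(C)C)C(C)C | intermediate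
11 | (Z)-sodium enolate of 4 (formed in the flask) | CON(C)/C([O-])=C/c1cc(C)c2cc(C(C)C)ccc(C)c1-2.[Na+] | intermediate
12 | (±)-(2R*,3S*)-2-(guaiazulen-3-yl)-N-methoxy-N,3-dimethyl-6-(triisopropylsilyloxy)hex-4-ynamide (the other diastereomer serves equally) | CON(C)C(=O)[C@@H](c1cc(C)c2cc(C(C)C)ccc(C)c1-2)[C@H](C)C#CCO[Si](C(C)C)(C(C)C)C(C)C | intermediate
13 | 1-propynylmagnesium bromide | CC#C[Mg]Br | starting material
14 | bromomagnesium hemiaminal chelate from 12 and 13 (formed in the flask, hemiaminal carbon undefined) | CC#CC(O[Mg]Br)(N(C)OC)[C@@H](c1cc(C)c2cc(C(C)C)ccc(C)c1-2)[C@H](C)C#CCO[Si](C(C)C)(C(C)C)C(C)C | intermediate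
15 | (±)-(5R*,6S*)-5-(guaiazulen-3-yl)-6-methyl-9-(triisopropylsilyloxy)nona-2,7-diyn-4-one (the other diastereomer serves equally) | CC#CC(=O)[C@@H](c1cc(C)c2cc(C(C)C)ccc(C)c1-2)[C@H](C)C#CCO[Si](C(C)C)(C(C)C)C(C)C | intermediate
16 | (guaiazulen-3-yl)methylidene(dimethyl)iminium dichlorophosphate (formed in the flask) | C[N+](C)=Cc1cc(C)c2cc(C(C)C)ccc(C)c1-2.[O-]P(=O)(Cl)Cl | intermediate
17 | guaiazulene-3-carbaldehyde | O=Cc1cc(C)c2cc(C(C)C)ccc(C)c1-2 | intermediate
18 | 3-ethynylguaiazulene | C#Cc1cc(C)c2cc(C(C)C)ccc(C)c1-2 | intermediate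
19 | (±)-trans-(2R*,3S*)-2,6-bis(guaiazulen-3-yl)-3,7-dimethyl-4-(triisopropylsilyloxymethyl)indan-1-one | C[C@H]1[C@H](c2cc(C)c3cc(C(C)C)ccc(C)c2-3)C(=O)c2c(C)c(-c3cc(C)c4cc(C(C)C)ccc(C)c3-4)cc(CO[Si](C(C)C)(C(C)C)C(C)C)c21 | intermediate
20 | (±)-C1 trimethylsilyl enol ether of 19, a 3-silyloxy-1H-indene (used crude) | C[C@H]1C(c2cc(C)c3cc(C(C)C)ccc(C)c2-3)=C(O[Si](C)(C)C)c2c(C)c(-c3cc(C)c4cc(C(C)C)ccc(C)c3-4)cc(CO[Si](C(C)C)(C(C)C)C(C)C)c21 | intermediate
21 | 2,6-bis(guaiazulen-3-yl)-3,7-dimethyl-4-(triisopropylsilyloxymethyl)inden-1-one | CC1=C(c2cc(C)c3cc(C(C)C)ccc(C)c2-3)C(=O)c2c(C)c(-c3cc(C)c4cc(C(C)C)ccc(C)c3-4)cc(CO[Si](C(C)C)(C(C)C)C(C)C)c21 | intermediate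
22 | 2,6-bis(guaiazulen-3-yl)-4-(hydroxymethyl)-3,7-dimethylinden-1-one | CC1=C(c2cc(C)c3cc(C(C)C)ccc(C)c2-3)C(=O)c2c(C)c(-c3cc(C)c4cc(C(C)C)ccc(C)c3-4)cc(CO)c21 | intermediate
23 | 2,6-bis(guaiazulen-3-yl)-3,7-dimethyl-1-oxoindene-4-carbaldehyde (CNP0222726.0) | CC1=C(c2cc(C)c3cc(C(C)C)ccc(C)c2-3)C(=O)c2c(C)c(-c3cc(C)c4cc(C(C)C)ccc(C)c3-4)cc(C=O)c21 | target

Total step count: 13. Longest linear sequence: 9 steps (3, 4, 5, 6, 7, 10, 11, 12, 13).

Steps most likely to fail

Step 10.
- **What may go wrong:** the terminal alkyne may insert in the opposite orientation, it may trimerise with itself, or the catalyst may be slowed by π-coordination of the azulenes.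
- **Fallback (sets out from 15 and 18, comes back at 19):** the third alkyne is tied to the C4 terminus through a temporary silicon tether, so orientation is no longer a matter of selectivity.
  - The silyl ether of 15 is cleaved with HF·pyridine to 5-(guaiazulen-3-yl)-9-hydroxy-6-methylnona-2,7-diyn-4-one F1.
  - Alkyne 18 is metallated with EtMgBr, which spares the seven-membered ring and the C4 methyl group, to bromomagnesium (guaiazulen-3-yl)acetylide F2.
  - Quenching with excess Me2SiCl2 gives chloro[(guaiazulen-3-yl)ethynyl]dimethylsilane F3.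
  - F3 silylates F1 (imidazole) to the silyl-ether-linked triyne F4.
  - Intramolecular cyclotrimerisation with RhCl(PPh3)3 or the catalyst of step 10 can only place silicon on C5 and the azulene on C6. It gives the benzoxasilole-fused indanone F5.
  - Bu4NF in wet THF cleaves Si–O and protodesilylates C5, which lies para to the acyl-bearing C7a, to the hydroxymethyl indanone F6.
  - TIPSCl/imidazole returns 19.

Step 11.
- **What may go wrong:** palladation may be slow at the crowded, fully substituted C2, so that protodesilylation back to the ketone competes. Palladium may also bind unproductively to the azulenes.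
- **Fallback (sets out from 20, comes back at 21):** a thermal selenoxide syn-elimination replaces the palladium β-hydride elimination.
  - Enol ether 20 reacts with PhSeCl (CH2Cl2, −78 °C) on the face opposite the C3 methyl group to give the 2-(phenylselanyl)indanone F7, with selenium cis to C3–H.
  - Oxidation with H2O2/pyridine at 0 °C gives the selenoxide F8.
  - F8 eliminates toward the only available β-hydrogen below room temperature and gives 21.

Step 6.
- **What may go wrong:** the base may eliminate methanesulfonic acid from the electrophile, attack may occur at the distal alkyne carbon with allene formation, or substitution between two secondary carbons next to the peri methyl group may be slow.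
- **Fallback (sets out from 3 and 9, comes back at 12):** a Nicholas reaction replaces the SN2 event by capture of a cobalt-stabilised propargylic cation.
  - Alcohol 9 is complexed with Co2(CO)8 to the hexacarbonyldicobalt complex F9.
  - Ester 3 is converted with TBSOTf/Et3N into the tert-butyldimethylsilyl ketene acetal F10.
  - BF3·OEt2 at −78 °C ionises F9 at the secondary carbinol in the presence of F10 and gives the cobalt-complexed ester F11.
  - Me3NO releases the alkyne as ethyl 2-(guaiazulen-3-yl)-3-methyl-6-(triisopropylsilyloxy)hex-4-ynoate F12.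
  - AlMe3/MeNHOMe·HCl converts F12 into 12.

Further compounds
F1 | step 10 | (±)-5-(guaiazulen-3-yl)-9-hydroxy-6-methylnona-2,7-diyn-4-one | CC#CC(=O)[C@@H](c1cc(C)c2cc(C(C)C)ccc(C)c1-2)[C@H](C)C#CCO
F2 | step 10 | bromomagnesium (guaiazulen-3-yl)acetylide | Br[Mg]C#Cc1cc(C)c2cc(C(C)C)ccc(C)c1-2
F3 | step 10 | chloro[(guaiazulen-3-yl)ethynyl]dimethylsilane | C[Si](C)(Cl)C#Cc1cc(C)c2cc(C(C)C)ccc(C)c1-2
F4 | step 10 | silyl-ether-linked triyne, the [(guaiazulen-3-yl)ethynyl]dimethylsilyl ether of F1 | CC#CC(=O)[C@@H](c1cc(C)c2cc(C(C)C)ccc(C)c1-2)[C@H](C)C#CCO[Si](C)(C)C#Cc1cc(C)c2cc(C(C)C)ccc(C)c1-2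
F5 | step 10 | benzoxasilole-fused indanone (C4–CH2–O–SiMe2–C5 ring on the skeleton of 19) | C[C@H]1[C@H](c2cc(C)c3cc(C(C)C)ccc(C)c2-3)C(=O)c2c(C)c(-c3cc(C)c4cc(C(C)C)ccc(C)c3-4)c3c(CO[Si]3(C)C)c21
F6 | step 10 | (±)-trans-2,6-bis(guaiazulen-3-yl)-4-(hydroxymethyl)-3,7-dimethylindan-1-one | C[C@H]1[C@H](c2cc(C)c3cc(C(C)C)ccc(C)c2-3)C(=O)c2c(C)c(-c3cc(C)c4cc(C(C)C)ccc(C)c3-4)cc(CO)c21
F7 | step 11 | (±)-2-(phenylselanyl) derivative of 19, selenium cis to C3–H | C[C@H]1[C@](c2cc(C)c3cc(C(C)C)ccc(C)c2-3)([Se]c2ccccc2)C(=O)c2c(C)c(-c3cc(C)c4cc(C(C)C)ccc(C)c3-4)cc(CO[Si](C(C)C)(C(C)C)C(C)C)c21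
F8 | step 11 | selenoxide of F7 | C[C@H]1[C@](c2cc(C)c3cc(C(C)C)ccc(C)c2-3)([Se](=O)c2ccccc2)C(=O)c2c(C)c(-c3cc(C)c4cc(C(C)C)ccc(C)c3-4)cc(CO[Si](C(C)C)(C(C)C)C(C)C)c21
F9 | step 6 | hexacarbonyldicobalt complex of 9 | C[C@H](O)C12C3(CO[Si](C(C)C)(C(C)C)C(C)C)[Co]1(=C=O)(=C=O)(=C=O)[Co]23(=C=O)(=C=O)=C=O
F10 | step 6 | tert-butyldimethylsilyl ketene acetal of 3 (double-bond geometry open) | CCOC(O[Si](C)(C)C(C)(C)C)=Cc1cc(C)c2cc(C(C)C)ccc(C)c1-2
F11 | step 6 | hexacarbonyldicobalt complex of F12 | CCOC(=O)[C@@H](c1cc(C)c2cc(C(C)C)ccc(C)c1-2)[C@H](C)C12C3(CO[Si](C(C)C)(C(C)C)C(C)C)[Co]1(=C=O)(=C=O)(=C=O)[Co]23(=C=O)(=C=O)=C=O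
F12 | step 6 | (±)-ethyl 2-(guaiazulen-3-yl)-3-methyl-6-(triisopropylsilyloxy)hex-4-ynoate | CCOC(=O)[C@@H](c1cc(C)c2cc(C(C)C)ccc(C)c1-2)[C@H](C)C#CCO[Si](C(C)C)(C(C)C)C(C)C
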